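**Retrosynthetic overview**

1. The ester C–O bond is cut first, then the C(sp3)–C(sp2) bond from cyclobutane C1 to the pentenyl unit (nickel radical cross-coupling, which sets the trans arrangement); this leaves 4-(4-iodo-2,2-dimethylcyclobutyl)butan-2-one.
2. Enabling feature: the ketone carbon of the 3-oxobutyl chain lies three atoms from ring carbon C2. Bonded to the neighbouring ring carbon C1 it is a carbinol carbon, so the iodo ketone is the ring-opened form of a cyclopentanol fused across C1–C2 of the cyclobutane, 2,6,6-trimethylbicyclo[3.2.0]heptan-2-ol.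
3. Opening that cyclobutane at the ring CH–CH bond (C1–C2) and the CH2–C(CH3)2 bond (C4–C3) gives the commercial 1,6-dien-3-ol (S)-linalool. Its vinyl and 2-methylprop-1-enyl groups are the two halves of the four-membered ring, and C(OH)(CH3)–CH2–CH2 is a temporary tether that already holds every carbon of the 3-oxobutyl chain.
4. Ring order: cyclobutane and temporary cyclopentane form together in one copper-catalysed [2+2] photocycloaddition. The strained cyclopentanol is then cut by alkoxy-radical β-scission, which unveils the methyl ketone and functionalises C1; the carbinol centre of linalool relays its configuration to C2 and is then destroyed.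

Key step: step 1

Assumption: (S)-(+)-linalool is bought in high enantiomeric purity, and the hydroxyl-bound (endo-OH) mode of the copper-catalysed photobicyclization is taken to dominate for this tertiary carbinol as it does for secondary 1,6-dien-3-ols.

**Route**

Step 1
Reactants: 1 (3S)-3,7-dimethylocta-1,6-dien-3-ol, (S)-(+)-linalool
Product: 2 (1R,2S,5R)-2,6,6-trimethylbicyclo[3.2.0]heptan-2-ol (cis-fused; hydroxyl endo, 2-methyl exo)
Conditions: (CuOTf)2·C6H6 (3 mol%), Et2O, hν (254 nm, quartz), 25 °C; chromatography to remove the exo-hydroxy epimer
Reagents that add atoms: none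
Why: Salomon–Kochi copper-catalysed intramolecular [2+2] photocycloaddition: monovalent copper binds the vinyl group, the trisubstituted alkene and the hydroxyl of 1, and excitation of this bis(alkene) complex joins the two alkenes, forming C1–C5 and C6–C7 of 2. The closest known reaction type is the CuOTf-catalysed photobicyclization of 1,6-dien-3-ols to bicyclo[3.2.0]heptan-2-ols. The three-atom tether allows only the parallel mode: the cyclopentane closes by bonding of the two inner alkene carbons (vinyl CH to prenyl CH, a 1,5-closure) and the cyclobutane closes when the outer carbons join (vinyl CH2 to C(CH3)2), which places the gem-dimethyl carbon next to the ring CH2. C1 and C5 must be cis because a three-atom bridge cannot span a trans-fused cyclobutane, and their absolute sense follows from the carbinol centre C2, whose copper-bound hydroxyl should end on the concave (endo) face with the methyl group exo. The step needs face selectivity relative to C2, since the exo-hydroxy epimer would give the enantiomeric series once C2 is destroyed in step 2; chelation and the smaller size of OH should secure it, and the minor epimer is removed by chromatography.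

Step 2
Reactants: 2 (1R,2S,5R)-2,6,6-trimethylbicyclo[3.2.0]heptan-2-ol
Product: 4 4-[(1S)-4-iodo-2,2-dimethylcyclobutyl]butan-2-one as a mixture of the two epimers at the iodine-bearing carbon, via bicyclic hypoiodite 3 (not isolated)
Conditions: PhI(OAc)2 (1.2 equiv), I2 (1.0 equiv), cyclohexane, visible light (tungsten lamp), 25 °C
Reagents that add atoms: iodine, [I][I]
Why: Suárez hypoiodite fragmentation: light cleaves the O–I bond of 3 to the tertiary alkoxy radical, whose β-scission at the C1–C2 bond (driven by loss of the strain of the cis-fused bicycle) gives the methyl ketone and a secondary cyclobutyl radical, expected to be favoured over the primary radical from C2–C3 scission, which takes up iodine; C5 is untouched and the new C–I centre may form as both epimers because step 4 erases it.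

Step 3
Reactants: 5 pent-4-yn-1-ol
Product: 6 4-bromopent-4-en-1-ol
Conditions: Et4N+ HBr2− (1.3 equiv), CH2Cl2, 40 °C
Reagents that add atoms: tetraethylammonium hydrogen dibromide, CC[N+](CC)(CC)CC.Br.[Br-]
Why: Markovnikov hydrobromination of the terminal alkyne by hydrogen dibromide places bromine on the internal carbon and gives the 2-bromo-1-alkene; no stereocentre is formed.

Step 4
Reactants: 4 4-[(1S)-4-iodo-2,2-dimethylcyclobutyl]butan-2-one; 6 4-bromopent-4-en-1-ol
Product: 7 4-[(1S,2R)-3,3-dimethyl-2-(3-oxobutyl)cyclobutyl]pent-4-en-1-ol (ring substituents trans)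
Conditions: NiBr2·DME (10 mol%), 4,4'-di-tert-butyl-2,2'-bipyridine (10 mol%), Zn dust (2 equiv), NaI (0.25 equiv), DMA, 25 °C; 6 in excess (1.5 equiv)
Reagents that add atoms: none
Why: Nickel-catalysed reductive cross-electrophile coupling: the alkenyl bromide adds oxidatively to zerovalent nickel, iodine abstraction from either epimer of 4 gives one cyclobutyl radical, and this is captured by nickel and coupled on the ring face remote from the neighbouring 3-oxobutyl chain, which should set the trans (1S,2R) arrangement.

Step 5
Reactants: 7 4-[(1S,2R)-3,3-dimethyl-2-(3-oxobutyl)cyclobutyl]pent-4-en-1-ol; 8 (9Z,12Z)-octadeca-9,12-dienoyl chloride (linoleoyl chloride)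
Product: 9 4-[(1S,2R)-3,3-dimethyl-2-(3-oxobutyl)cyclobutyl]pent-4-en-1-yl (9Z,12Z)-octadeca-9,12-dienoate (IN0146)
Conditions: pyridine (2 equiv), DMAP (5 mol%), CH2Cl2, 0 °C to 25 °C
Reagents that add atoms: none
Why: DMAP-catalysed acylation of the primary alcohol by the acid chloride; the ketone, the 1,1-disubstituted alkene and the skipped (Z,Z)-diene are inert under these conditions and no stereocentre is touched.

**Compound list**

1 | (3S)-3,7-dimethylocta-1,6-dien-3-ol, (S)-(+)-linalool | C=C[C@@](C)(O)CCC=C(C)C | starting material
2 | (1R,2S,5R)-2,6,6-trimethylbicyclo[3.2.0]heptan-2-ol | C[C@]1(O)CC[C@@H]2[C@H]1CC2(C)C | intermediate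
3 | (1R,2S,5R)-2,6,6-trimethylbicyclo[3.2.0]heptan-2-yl hypoiodite | C[C@]1(OI)CC[C@@H]2[C@H]1CC2(C)C | intermediate (not isolated)
4 | 4-[(1S)-4-iodo-2,2-dimethylcyclobutyl]butan-2-one, both epimers at the iodine-bearing carbon | CC(=O)CC[C@@H]1C(I)CC1(C)C | intermediate
5 | pent-4-yn-1-ol | C#CCCCO | starting material
6 | 4-bromopent-4-en-1-ol | C=C(Br)CCCO | intermediate
7 | 4-[(1S,2R)-3,3-dimethyl-2-(3-oxobutyl)cyclobutyl]pent-4-en-1-ol | C=C(CCCO)[C@H]1CC(C)(C)[C@@H]1CCC(C)=O | intermediate
8 | (9Z,12Z)-octadeca-9,12-dienoyl chloride | CCCCC/C=C\C/C=C\CCCCCCCC(Cl)=O | starting material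
9 | 4-[(1S,2R)-3,3-dimethyl-2-(3-oxobutyl)cyclobutyl]pent-4-en-1-yl (9Z,12Z)-octadeca-9,12-dienoate | C=C(CCCOC(=O)CCCCCCC/C=C\C/C=C\CCCCC)[C@H]1CC(C)(C)[C@@H]1CCC(C)=O | target

**Step count and risks**

Total: 5 steps. Longest linear sequence: 4 steps (steps 1, 2, 4 and 5, from 1).

Steps most likely to fail:

Step 2. The β-scission may take the other course, that is cleavage of the C2–C3 bond to a primary radical or loss of the methyl group, because a cyclobutyl radical is only a little more stable than a primary one; a regioisomeric iodo ketone would then contaminate 4. The fallback replaces the radical scission by a polar retro-Claisen ring opening, whose regiochemistry is fixed by the position of an acetyl group, and replaces the halide coupling by a decarboxylative one. It does not branch from an intermediate: it replaces 1 to 4, sets out from compound 6 (kept as coupling partner) together with commercial 5-bromo-2-methylpent-2-ene and acrolein, and comes back to the route at compound 7. Mg in THF gives (4-methylpent-3-en-1-yl)magnesium bromide F1, which adds to acrolein (THF, −78 °C) to give racemic 7-methylocta-1,6-dien-3-ol F2. Sharpless kinetic resolution (Ti(OiPr)4, (2S,3S)-diisopropyl tartrate, t-BuOOH, CH2Cl2, −20 °C) should leave (3S)-7-methylocta-1,6-dien-3-ol F3 unreacted. The conditions of step 1 should turn F3 into (1R,2S,5R)-6,6-dimethylbicyclo[3.2.0]heptan-2-ol F4, and Dess–Martin periodinane oxidises it to (1R,5R)-6,6-dimethylbicyclo[3.2.0]heptan-2-one F5. Claisen acetylation (NaH, EtOAc, THF) at the α-CH2 gives (1R,5R)-3-acetyl-6,6-dimethylbicyclo[3.2.0]heptan-2-one F6. Aqueous NaOH with heating attacks the strained ring carbonyl and opens the cyclopentanone by retro-Claisen cleavage to (1R,2R)-3,3-dimethyl-2-(3-oxobutyl)cyclobutane-1-carboxylic acid F7. Decarboxylative nickel/photoredox coupling of F7 with 6 (Ir[dF(CF3)ppy]2(dtbbpy)PF6, NiCl2·DME, 4,4'-di-tert-butyl-2,2'-bipyridine, DBU, DMSO, blue LEDs) passes through the same cyclobutyl radical as step 4 and should give 7.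

Step 4. The coupling may be lost to reductive homocoupling of either halide, simple reduction of the iodide, reclosure of an alkylzinc onto the ketone, or poor face selectivity at the cyclobutyl radical. The fallback is a polar Negishi coupling in which the C–Zn centre settles under thermodynamic control; it sets out from 4 and 6 and comes back at 7. Compound 6 is silylated (TBSCl, imidazole, DMF) to tert-butyl[(4-bromopent-4-en-1-yl)oxy]dimethylsilane F8. Zinc insertion into 4 (Zn dust, LiCl, THF, 25 °C) gives [(2S)-3,3-dimethyl-2-(3-oxobutyl)cyclobutyl]zinc iodide F9 (not isolated), which should equilibrate to the isomer with zinc trans to the chain. Coupling of F9 with F8 (Pd(OAc)2, SPhos, THF, 25 °C) with retention should give tert-butyl({4-[(1S,2R)-3,3-dimethyl-2-(3-oxobutyl)cyclobutyl]pent-4-en-1-yl}oxy)dimethylsilane F10, and Bu4NF in THF returns 7.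

Step 1. The tertiary carbinol may control the ring-fusion face incompletely (an endo/exo mixture lowers the enantiomeric purity of everything downstream), turnover may be slow because the trisubstituted alkene binds copper weakly, and traces of TfOH may ionise the tertiary allylic alcohol. The fallback moves stereocontrol to a secondary carbinol and builds the quaternary carbinol afterwards. Like the fallback to step 2 it sets out from commercial 5-bromo-2-methylpent-2-ene and acrolein in place of 1, and it comes back at compound 2. It follows that fallback through F1, F2, F3 and F4 to ketone F5; the secondary dienol is the well-precedented endo-selective case, is not prone to ionisation, and takes its enantiomeric purity from the kinetic resolution. MeMgBr (Et2O, −78 °C) should then add to F5 from the convex face, placing the new methyl group exo and the hydroxyl endo, which is 2. It makes no compound beyond those already listed (entry F0).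

**Further compounds**

F1 | step 2 | (4-methylpent-3-en-1-yl)magnesium bromide | CC(C)=CCC[Mg]Br
F2 | step 2 | racemic 7-methylocta-1,6-dien-3-ol | C=CC(O)CCC=C(C)C
F3 | step 2 | (3S)-7-methylocta-1,6-dien-3-ol | C=C[C@@H](O)CCC=C(C)C
F4 | step 2 | (1R,2S,5R)-6,6-dimethylbicyclo[3.2.0]heptan-2-ol | O[C@H]1CC[C@@H]2[C@H]1CC2(C)C
F5 | step 2 | (1R,5R)-6,6-dimethylbicyclo[3.2.0]heptan-2-one | O=C1CC[C@@H]2[C@H]1CC2(C)C
F6 | step 2 | (1R,5R)-3-acetyl-6,6-dimethylbicyclo[3.2.0]heptan-2-one (C3 epimers, partly enolised) | CC(=O)C1C[C@@H]2[C@@H](CC2(C)C)C1=O
F7 | step 2 | (1R,2R)-3,3-dimethyl-2-(3-oxobutyl)cyclobutane-1-carboxylic acid | CC(=O)CC[C@@H]1[C@H](C(=O)O)CC1(C)C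
F8 | step 4 | tert-butyl[(4-bromopent-4-en-1-yl)oxy]dimethylsilane | C=C(Br)CCCO[Si](C)(C)C(C)(C)C
F9 | step 4 | [(2S)-3,3-dimethyl-2-(3-oxobutyl)cyclobutyl]zinc iodide | CC(=O)CC[C@@H]1C([Zn]I)CC1(C)C
F10 | step 4 | tert-butyl({4-[(1S,2R)-3,3-dimethyl-2-(3-oxobutyl)cyclobutyl]pent-4-en-1-yl}oxy)dimethylsilane | C=C(CCCO[Si](C)(C)C(C)(C)C)[C@H]1CC(C)(C)[C@@H]1CCC(C)=O
F0 | step 1 | none | none
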